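**Retrosynthetic overview**

1. The strategy rests on the dihydrofuran ring O1–C2–C3–C3a–C7a of target 12, with the aryl group on C2 and a one-carbon group on C3. It is the pyranone ring of a 2-arylchroman-4-one with the carbonyl carbon C4 pushed out of the ring. So 12 ⇐ diester 11 (hydride reduction) ⇐ (2S)-flavanone 9 by oxidative ring contraction: ring A carbon C4a moves from C4 to C3, making C3–C3a, and C4 becomes the ester carbon.
2. 9 ⇐ chromone 5 + arylboronic acid 8 by enantioselective conjugate addition, which sets C2. The syringyl phenol is pivaloylated before this step, so the flavanone never carries a free para-hydroxyaryl group that could ionise C2.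
3. 5 ⇐ ortho-hydroxyacetophenone 3 (enaminone cyclisation) ⇐ Fries rearrangement of acetate 2 ⇐ methyl dihydroferulate 1; 8 ⇐ boronate 6 (pivaloylation, pinacol cleavage).
4. Ring order: rings A and B are bought; the pyranone ring is closed in step 3 and contracted to the dihydrofuran ring in step 7.

Key step: step 7

**Route**

Step 1
Reactants: 1 methyl 3-(4-hydroxy-3-methoxyphenyl)propanoate
Product: 2 methyl 3-(4-acetoxy-3-methoxyphenyl)propanoate
Conditions: Ac2O (1.5 equiv), pyridine, DMAP (cat.), CH2Cl2, rt
Reagents that add atoms: acetic anhydride, CC(=O)OC(C)=O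
Why: Plain O-acylation of a phenol, which installs the acyl group that the Fries rearrangement will move onto the ring.

Step 2
Reactants: 2 methyl 3-(4-acetoxy-3-methoxyphenyl)propanoate
Product: 3 methyl 3-(3-acetyl-4-hydroxy-5-methoxyphenyl)propanoate
Conditions: BF3·OEt2 (3 equiv), neat, 90 °C; then H2O
Reagents that add atoms: none
Why: Fries rearrangement, in which the Lewis acid moves the acetyl group from oxygen to the only free ortho carbon (the para position carries the side chain), while BF3 should leave the aryl methyl ether and the methyl ester alone.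

Step 3
Reactants: 3 methyl 3-(3-acetyl-4-hydroxy-5-methoxyphenyl)propanoate
Product: 5 methyl 3-(8-methoxy-4-oxo-4H-chromen-6-yl)propanoate, via enaminone 4 (not isolated)
Conditions: Me2NCH(OMe)2 (3 equiv), toluene, 100 °C; concentrate; then conc. HCl, CH2Cl2, 40 °C
Reagents that add atoms: N,N-dimethylformamide dimethyl acetal, COC(OC)N(C)C
Why: Enaminone formation at the methyl ketone, followed by acid-promoted 6-endo addition of the phenol oxygen to the enaminone β-carbon and loss of dimethylamine, is the standard route to a 2,3-unsubstituted chromone.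

Step 4
Reactants: 6 2,6-dimethoxy-4-(4,4,5,5-tetramethyl-1,3,2-dioxaborolan-2-yl)phenol
Product: 7 2,6-dimethoxy-4-(4,4,5,5-tetramethyl-1,3,2-dioxaborolan-2-yl)phenyl pivalate
Conditions: t-BuCOCl (1.5 equiv), Et3N (2 equiv), DMAP (0.2 equiv), CH2Cl2, 0 °C to rt
Reagents that add atoms: pivaloyl chloride, CC(C)(C)C(=O)Cl
Why: DMAP-catalysed acylation of the hindered phenol gives a robust electron-withdrawing ester that suppresses protodeboronation now and ring B participation in step 7.

Step 5
Reactants: 7 2,6-dimethoxy-4-(4,4,5,5-tetramethyl-1,3,2-dioxaborolan-2-yl)phenyl pivalate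
Product: 8 [3,5-dimethoxy-4-(pivaloyloxy)phenyl]boronic acid
Conditions: NaIO4 (3 equiv), NH4OAc (3 equiv), acetone/H2O 1:1, rt
Reagents that add atoms: water, O
Why: Oxidative cleavage of the pinacol by periodate drives hydrolysis of the boronic ester under near-neutral conditions that the aryl pivalate tolerates, giving the free boronic acid needed for transmetalation to palladium.

Step 6
Reactants: 5 methyl 3-(8-methoxy-4-oxo-4H-chromen-6-yl)propanoate, 8 [3,5-dimethoxy-4-(pivaloyloxy)phenyl]boronic acid (2 equiv)
Product: 9 methyl 3-[(2S)-2-[3,5-dimethoxy-4-(pivaloyloxy)phenyl]-8-methoxy-4-oxochroman-6-yl]propanoate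
Conditions: Pd(OCOCF3)2 (5 mol%), (R)-t-BuPyOx [(R)-4-tert-butyl-2-(pyridin-2-yl)-4,5-dihydrooxazole] (6 mol%), NH4PF6 (30 mol%), H2O (5 equiv), ClCH2CH2Cl, 60 °C
Reagents that add atoms: none
Why: Asymmetric conjugate addition of an arylboronic acid to a chromone under cationic divalent palladium/pyridine-oxazoline catalysis (transmetalation, enantioface-selective insertion of C2=C3 into the aryl–palladium bond, protonolysis of the enolate) sets C2 under base-free conditions that do not open the flavanone; the R ligand is expected to give 2S by analogy with the facial model for cyclic enones, and the antipodal ligand is used if the sense proves opposite.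

Step 7
Reactants: 9 methyl 3-[(2S)-2-[3,5-dimethoxy-4-(pivaloyloxy)phenyl]-8-methoxy-4-oxochroman-6-yl]propanoate
Product: 11 methyl (2S,3S)-2-[3,5-dimethoxy-4-(pivaloyloxy)phenyl]-7-methoxy-5-(3-methoxy-3-oxopropyl)-2,3-dihydro-1-benzofuran-3-carboxylate, via methyl enol ether 10 (not isolated)
Conditions: PhI(OAc)2 (1.2 equiv), conc. H2SO4 (1 equiv), HC(OMe)3, 0 °C to rt; then aq. NaHCO3
Reagents that add atoms: trimethyl orthoformate, COC(OC)OC; water, O
Why: Acid and trimethyl orthoformate turn the C4 ketone into the 4-methoxy-2H-chromene 10, whose C3 is attacked by the electrophilic trivalent iodine of acid-activated PhI(OAc)2 on the face anti to the C2 aryl group while methanol adds at C4 to give the dimethyl ketal. The ring A carbon C4a, antiperiplanar to the C3–I bond, then shifts from C4 to C3 with inversion at C3 as iodobenzene departs, forming the C3–C3a bond and leaving an exocyclic dimethoxycarbenium ion that ends as the methyl ester. The closest known reaction type is the hypervalent iodine (or thallium trinitrate) oxidative ring contraction of flavanones in acidic orthoformate to methyl trans-2-aryl-2,3-dihydrobenzofuran-3-carboxylates. The five-membered ring is closed by ring contraction, a 1,2-shift inside the six-membered ring, not by a cyclisation. C2 is not touched and directs the new C3 centre: anti iodination followed by invertive migration places the ester trans to the aryl group, which is also the thermodynamically preferred arrangement. The step needs migration of ring A in preference to the 2→3 shift of ring B (isoflavone), to dehydrogenation (flavone) and to ionisation at C2; the ring oxygen ortho to the migrating carbon stabilises the bridged transition state, and the pivalate keeps ring B a poor migrating group and a poor stabiliser of a C2 cation.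

Step 8
Reactants: 11 methyl (2S,3S)-2-[3,5-dimethoxy-4-(pivaloyloxy)phenyl]-7-methoxy-5-(3-methoxy-3-oxopropyl)-2,3-dihydro-1-benzofuran-3-carboxylate
Product: 12 4-[(2S,3R)-3-(hydroxymethyl)-5-(3-hydroxypropyl)-7-methoxy-2,3-dihydro-1-benzofuran-2-yl]-2,6-dimethoxyphenol
Conditions: LiAlH4 (5 equiv), THF, 0 °C to rt; then EtOAc, aq. potassium sodium tartrate
Reagents that add atoms: none
Why: Hydride reduction takes both methyl esters to primary alcohols and cleaves the aryl pivalate to the phenol in one operation without touching C2 or C3 (the C3 descriptor changes from S to R only because the CIP priorities change; the trans arrangement is unchanged).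

**Compound list**

1 | methyl 3-(4-hydroxy-3-methoxyphenyl)propanoate (methyl dihydroferulate) | COC(=O)CCc1ccc(O)c(OC)c1 | starting material
2 | methyl 3-(4-acetoxy-3-methoxyphenyl)propanoate | COC(=O)CCc1ccc(OC(C)=O)c(OC)c1 | intermediate
3 | methyl 3-(3-acetyl-4-hydroxy-5-methoxyphenyl)propanoate | COC(=O)CCc1cc(OC)c(O)c(C(C)=O)c1 | intermediate
4 | methyl 3-{3-[(E)-3-(dimethylamino)prop-2-enoyl]-4-hydroxy-5-methoxyphenyl}propanoate (enaminone, not isolated) | COC(=O)CCc1cc(OC)c(O)c(C(=O)/C=C/N(C)C)c1 | intermediate
5 | methyl 3-(8-methoxy-4-oxo-4H-chromen-6-yl)propanoate | COC(=O)CCc1cc(OC)c2occc(=O)c2c1 | intermediate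
6 | 2,6-dimethoxy-4-(4,4,5,5-tetramethyl-1,3,2-dioxaborolan-2-yl)phenol | COc1cc(cc(OC)c1O)B1OC(C)(C)C(C)(C)O1 | starting material
7 | 2,6-dimethoxy-4-(4,4,5,5-tetramethyl-1,3,2-dioxaborolan-2-yl)phenyl pivalate | COc1cc(cc(OC)c1OC(=O)C(C)(C)C)B1OC(C)(C)C(C)(C)O1 | intermediate
8 | [3,5-dimethoxy-4-(pivaloyloxy)phenyl]boronic acid | COc1cc(B(O)O)cc(OC)c1OC(=O)C(C)(C)C | intermediate
9 | methyl 3-[(2S)-2-[3,5-dimethoxy-4-(pivaloyloxy)phenyl]-8-methoxy-4-oxochroman-6-yl]propanoate | COc1cc([C@H]2Oc3c(OC)cc(CCC(=O)OC)cc3C(=O)C2)cc(OC)c1OC(=O)C(C)(C)C | intermediate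
10 | methyl 3-[(2S)-2-[3,5-dimethoxy-4-(pivaloyloxy)phenyl]-4,8-dimethoxy-2H-chromen-6-yl]propanoate (methyl enol ether, not isolated) | COc1cc([C@H]2Oc3c(OC)cc(CCC(=O)OC)cc3C(OC)=C2)cc(OC)c1OC(=O)C(C)(C)C | intermediate
11 | methyl (2S,3S)-2-[3,5-dimethoxy-4-(pivaloyloxy)phenyl]-7-methoxy-5-(3-methoxy-3-oxopropyl)-2,3-dihydro-1-benzofuran-3-carboxylate (trans) | COc1cc([C@H]2Oc3c(OC)cc(CCC(=O)OC)cc3[C@@H]2C(=O)OC)cc(OC)c1OC(=O)C(C)(C)C | intermediate
12 | 4-[(2S,3R)-3-(hydroxymethyl)-5-(3-hydroxypropyl)-7-methoxy-2,3-dihydro-1-benzofuran-2-yl]-2,6-dimethoxyphenol | COc1cc([C@H]2Oc3c(OC)cc(CCCO)cc3[C@@H]2CO)cc(OC)c1O | target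

**Step count**

Total: 8 steps. Longest linear sequence: 6 steps (steps 1, 2, 3, 6, 7, 8); steps 4 and 5 form the short side branch.

**Steps most likely to fail**

Step 7. The iodonium intermediate may collapse by other paths. Ring B may shift from C2 to C3, or hydrogen may be lost to give the flavone. The oxidant may attack the oxygenated arenes. Acid may ionise C2 and erode the enantiomeric purity.
The fallback keeps the same bond change but uses a carbene instead of an iodonium leaving group. It sets out from 9 and comes back at 11.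
- The kinetic lithium enolate of 9 (LiN(SiMe3)2, THF, −78 °C) would be acylated with 2,2,2-trifluoroethyl trifluoroacetate to give methyl 3-[(2S)-2-[3,5-dimethoxy-4-(pivaloyloxy)phenyl]-8-methoxy-4-oxo-3-(trifluoroacetyl)chroman-6-yl]propanoate F1.
- Detrifluoroacetylative diazo transfer (MeSO2N3, Et3N, MeCN) would give methyl 3-[(2R)-3-diazo-2-[3,5-dimethoxy-4-(pivaloyloxy)phenyl]-8-methoxy-4-oxochroman-6-yl]propanoate F2. The descriptor changes by priority only.
- Irradiation of F2 in methanol should trigger a Wolff rearrangement. The same ring A carbon migrates to C3, and the exocyclic ketene is trapped by methanol.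
- A mixture of C3 epimers is expected. Brief treatment with DBU in CH2Cl2 should move it to the trans ester 11.

Step 6. Enantioface discrimination may be poor, or insertion of the vinylogous-ester C2=C3 bond may be slow. Boronic acid 8 may be lost by protodeboronation or homocoupling.
The fallback builds the flavanone racemic and resolves it. It sets out from 3 and comes back at 9.
- Syringaldehyde would be pivaloylated (t-BuCOCl, Et3N, DMAP) to 4-formyl-2,6-dimethoxyphenyl pivalate F3.
- Amine-mediated aldol condensation and oxa-Michael closure of 3 with F3 (pyrrolidine, MeOH, 60 °C) should give racemic methyl 3-[2-[3,5-dimethoxy-4-(pivaloyloxy)phenyl]-8-methoxy-4-oxochroman-6-yl]propanoate F4.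
- Kinetic resolution by asymmetric transfer hydrogenation (RuCl(p-cymene)(TsDPEN), HCO2H/Et3N) would follow. The ligand enantiomer is chosen so that the 2R ketone is reduced faster.
- The 2R ketone would be converted into methyl 3-[(2R,4R)-2-[3,5-dimethoxy-4-(pivaloyloxy)phenyl]-4-hydroxy-8-methoxychroman-6-yl]propanoate F5. Unreacted 9 would be recovered enantioenriched and separated by chromatography.

Step 2. The acetyl group may be delivered to the carbon para to the methoxy group instead of ortho to the phenol oxygen. The rearrangement may stop short, or the neighbouring methyl ether may be partly cleaved.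
The fallback builds the acetyl group ortho to oxygen by a directed route. It sets out from 1, bypasses 2, and comes back at 3.
- Magnesium phenoxide-directed ortho-formylation (MgCl2, Et3N, paraformaldehyde, MeCN, reflux) should give methyl 3-(3-formyl-4-hydroxy-5-methoxyphenyl)propanoate F6.
- Chemoselective addition of MeMgBr (2.2 equiv, THF, −78 °C) to the aldehyde would give racemic methyl 3-[4-hydroxy-3-(1-hydroxyethyl)-5-methoxyphenyl]propanoate F7.
- Benzylic oxidation with MnO2 in CH2Cl2 should give 3.

**Further compounds**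

F1 | step 7 | methyl 3-[(2S)-2-[3,5-dimethoxy-4-(pivaloyloxy)phenyl]-8-methoxy-4-oxo-3-(trifluoroacetyl)chroman-6-yl]propanoate (C3 unassigned, largely enolised) | COc1cc([C@H]2Oc3c(OC)cc(CCC(=O)OC)cc3C(=O)C2C(=O)C(F)(F)F)cc(OC)c1OC(=O)C(C)(C)C
F2 | step 7 | methyl 3-[(2R)-3-diazo-2-[3,5-dimethoxy-4-(pivaloyloxy)phenyl]-8-methoxy-4-oxochroman-6-yl]propanoate | COc1cc([C@H]2Oc3c(OC)cc(CCC(=O)OC)cc3C(=O)C2=[N+]=[N-])cc(OC)c1OC(=O)C(C)(C)C
F3 | step 6 | 4-formyl-2,6-dimethoxyphenyl pivalate | COc1cc(C=O)cc(OC)c1OC(=O)C(C)(C)C
F4 | step 6 | racemic methyl 3-[2-[3,5-dimethoxy-4-(pivaloyloxy)phenyl]-8-methoxy-4-oxochroman-6-yl]propanoate | COc1cc(C2Oc3c(OC)cc(CCC(=O)OC)cc3C(=O)C2)cc(OC)c1OC(=O)C(C)(C)C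
F5 | step 6 | methyl 3-[(2R,4R)-2-[3,5-dimethoxy-4-(pivaloyloxy)phenyl]-4-hydroxy-8-methoxychroman-6-yl]propanoate | COc1cc([C@@H]2Oc3c(OC)cc(CCC(=O)OC)cc3[C@H](O)C2)cc(OC)c1OC(=O)C(C)(C)C
F6 | step 2 | methyl 3-(3-formyl-4-hydroxy-5-methoxyphenyl)propanoate | COC(=O)CCc1cc(OC)c(O)c(C=O)c1
F7 | step 2 | racemic methyl 3-[4-hydroxy-3-(1-hydroxyethyl)-5-methoxyphenyl]propanoate | COC(=O)CCc1cc(OC)c(O)c(C(C)O)c1
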